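**Plan**
Target 13 is 5,7-dihydroxy-6,8-dimethyl-2-nonadecylchromen-4-one. It has a fully substituted benzenoid ring A, a pyranone ring B and no stereocentre, so no stereocontrol is needed.
Retrosynthesis: the O1–C2 bond of ring B is cut first, back to an O-methylated aryl ynone. Next come the two bonds at the carbonyl carbon, C4a–C4 and C4–C3, and last the acetylene–chain bond and the two aryl–CH3 bonds.
Enabling feature: C4 is a single carbonyl carbon between aryl carbon C4a of ring A and C3, and C3, C2 and the C19 chain together make up a terminal C21 alkyne. C4 can therefore arrive as CO, and the mirror-symmetric 2,4,6-trioxygenated ring A makes both ortho oxygens equivalent for closure.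
Forward: ring A is bought as 1,3,5-trimethoxybenzene, methylated twice and iodinated, and the chain is joined to acetylide. Iodide, CO and alkyne merge in step 5 with no ring formed. Ring B arises last (steps 6 and 7) through an enaminone, ether cleavage and 6-endo addition–elimination.

Key step: step 5

Remark: enaminone 11 is drawn as the E isomer expected from addition of a secondary amine. Its push–pull C=C bond rotates easily and the geometry is lost in step 7.

**Step 1**
Reactants: 1 1,3,5-trimethoxybenzene
Product: 3 2,4,6-trimethoxytoluene, via 2,4,6-trimethoxyphenyllithium 2 (not isolated)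
Conditions: n-BuLi, THF, 0 °C to rt; MeI, 0 °C to rt
Reagents that add atoms: iodomethane, CI
Why: Directed ortho-metalation places lithium on a ring carbon flanked by two methoxy groups (all three C–H sites are equivalent), and the aryllithium is methylated by SN2 attack on iodomethane.

**Step 2**
Reactants: 3 2,4,6-trimethoxytoluene
Product: 5 1,3,5-trimethoxy-2,4-dimethylbenzene, via 2,4,6-trimethoxy-3-methylphenyllithium 4 (not isolated)
Conditions: n-BuLi, TMEDA, THF, 0 °C to rt; MeI, 0 °C to rt
Reagents that add atoms: iodomethane, CI
Why: A second directed ortho-metalation occurs at one of the two equivalent C–H sites between methoxy groups, which are kinetically far more acidic than the benzylic methyl, and quenching with iodomethane installs the second methyl group.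

**Step 3**
Reactants: 5 1,3,5-trimethoxy-2,4-dimethylbenzene
Product: 6 2-iodo-1,3,5-trimethoxy-4,6-dimethylbenzene
Conditions: NIS, cat. TFA, MeCN, rt, dark
Reagents that add atoms: N-iodosuccinimide, O=C1CCC(=O)N1I
Why: Electrophilic aromatic iodination can only occur at the single remaining ring C–H, which is activated ortho, ortho and para by three methoxy groups.

**Step 4**
Reactants: 7 1-bromononadecane
Product: 8 henicos-1-yne
Conditions: LiC≡CH·H2NCH2CH2NH2, DMSO/THF, 0 °C to rt
Reagents that add atoms: lithium acetylide–ethylenediamine complex, [Li]C#C.NCCN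
Why: SN2 alkylation of the diamine-stabilised lithium acetylide by an unhindered primary bromide in a dipolar aprotic medium is the standard route to long-chain terminal alkynes, and the mild temperature prevents migration of the triple bond.

**Step 5**
Reactants: 6 2-iodo-1,3,5-trimethoxy-4,6-dimethylbenzene; 8 henicos-1-yne; 9 carbon monoxide
Product: 10 1-(2,4,6-trimethoxy-3,5-dimethylphenyl)docos-2-yn-1-one
Conditions: PdCl2(PPh3)2 (5 mol %), Et3N, toluene, CO (10 bar), 70 °C, autoclave
Reagents that add atoms: none
Why: PdCl2(PPh3)2 is reduced in the flask to zerovalent palladium, which inserts into the only C–I bond of 6; CO then binds and the aryl group migrates onto it, forming the C4a–C4 bond in an aroylpalladium iodide. Alkyne 8 coordinates to this electrophilic divalent palladium centre, Et3N takes the acetylenic proton, and reductive elimination from the aroyl(alkynyl)palladium species forms the C4–C3 bond and returns zerovalent palladium. This is the copper-free carbonylative Sonogashira coupling of aryl iodides with terminal alkynes, well known for electron-rich and ortho-alkoxy iodides. No ring closes and no stereocentre is created, because all three ring-A oxygens stay methylated and cannot attack the new ynone. The selectivity required is CO uptake ahead of direct alkynylation, and it is secured by the two ortho methoxy groups, which shield the arylpalladium species from the alkyne while their bulk and the electron-rich ring speed aryl migration to CO, helped by 10 bar of CO and the absence of a copper acetylide. The temperature is kept at 70 °C so that the propargylic CH2 of 10 is not drawn into phosphine- or base-induced isomerisation to a dienone.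

**Step 6**
Reactants: 10 1-(2,4,6-trimethoxy-3,5-dimethylphenyl)docos-2-yn-1-one
Product: 11 (E)-3-(diethylamino)-1-(2,4,6-trimethoxy-3,5-dimethylphenyl)docos-2-en-1-one
Conditions: Et2NH, THF/EtOH, rt to 40 °C
Reagents that add atoms: diethylamine, CCNCC
Why: Aza-Michael addition of a secondary amine to the ynone gives the push–pull enaminone, which masks the triple bond against bromide addition in the next step and marks the future C2 as the only electrophilic carbon, so closure must be 6-endo and not 5-exo.

**Step 7**
Reactants: 11 (E)-3-(diethylamino)-1-(2,4,6-trimethoxy-3,5-dimethylphenyl)docos-2-en-1-one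
Product: 13 5,7-dihydroxy-6,8-dimethyl-2-nonadecylchromen-4-one, via trihydroxyaryl enaminone 12 (not isolated)
Conditions: BBr3 (6 equiv), CH2Cl2, −78 °C to rt; H2O; then 2 M aq HCl, THF, 60 °C
Reagents that add atoms: none
Why: BBr3 cleavage of the aryl methyl ethers (carbonyl-assisted at both ortho positions) frees 12, whose ortho hydroxyl adds to the protonated enaminone carbon and expels diethylamine in the standard acid closure of o-hydroxyaryl enaminones to chromones (6-endo addition–elimination); the two ortho hydroxyls are equivalent, so only one chromone can form, and hydrolysis to the 1,3-diketone or a Wessely–Moser ring opening would lead back to the same product.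

**Compound list**
1 | 1,3,5-trimethoxybenzene | COc1cc(OC)cc(OC)c1 | starting material
2 | 2,4,6-trimethoxyphenyllithium | [Li]c1c(OC)cc(OC)cc1OC | intermediate
3 | 2,4,6-trimethoxytoluene | Cc1c(OC)cc(OC)cc1OC | intermediate
4 | 2,4,6-trimethoxy-3-methylphenyllithium | [Li]c1c(OC)cc(OC)c(C)c1OC | intermediate
5 | 1,3,5-trimethoxy-2,4-dimethylbenzene | COc1cc(OC)c(C)c(OC)c1C | intermediate
6 | 2-iodo-1,3,5-trimethoxy-4,6-dimethylbenzene | COc1c(C)c(OC)c(C)c(OC)c1I | intermediate
7 | 1-bromononadecane | CCCCCCCCCCCCCCCCCCCBr | starting material
8 | henicos-1-yne | CCCCCCCCCCCCCCCCCCCC#C | intermediate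
9 | carbon monoxide | [C-]#[O+] | starting material
10 | 1-(2,4,6-trimethoxy-3,5-dimethylphenyl)docos-2-yn-1-one | CCCCCCCCCCCCCCCCCCCC#CC(=O)c1c(OC)c(C)c(OC)c(C)c1OC | intermediate
11 | (E)-3-(diethylamino)-1-(2,4,6-trimethoxy-3,5-dimethylphenyl)docos-2-en-1-one | CCN(CC)/C(CCCCCCCCCCCCCCCCCCC)=C/C(=O)c1c(OC)c(C)c(OC)c(C)c1OC | intermediate
12 | (E)-3-(diethylamino)-1-(2,4,6-trihydroxy-3,5-dimethylphenyl)docos-2-en-1-one | CCN(CC)/C(CCCCCCCCCCCCCCCCCCC)=C/C(=O)c1c(O)c(C)c(O)c(C)c1O | intermediate
13 | 5,7-dihydroxy-6,8-dimethyl-2-nonadecylchromen-4-one | CCCCCCCCCCCCCCCCCCCc1cc(=O)c2c(O)c(C)c(O)c(C)c2o1 | target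

**Step count**
Total step count: 7.
Longest linear sequence: 6 (steps 1, 2, 3, 5, 6, 7). Step 4 is a one-step side branch.

**Steps most likely to fail**

Step 5. Oxidative addition into the hindered, electron-rich C–I bond may be sluggish under CO. Alkynylation may also proceed without CO uptake, or the ynone may isomerise on prolonged heating. The fallback sets out from 5 and 8 and comes back at 10, building the carbonyl carbon at the aldehyde level. Vilsmeier–Haack formylation of 5 (POCl3, DMF) should give 2,4,6-trimethoxy-3,5-dimethylbenzaldehyde F1. Deprotonation of 8 with n-BuLi in THF at −78 °C gives lithium henicos-1-yn-1-ide F2. This adds to F1 to give racemic 1-(2,4,6-trimethoxy-3,5-dimethylphenyl)docos-2-yn-1-ol F3. Oxidation of this benzylic, propargylic alcohol with MnO2 in CH2Cl2 then delivers 10.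

Step 7. Cleavage of the ether para to the carbonyl may stay incomplete, the enaminone may break down under the Lewis acid, or the electron-rich aryl ketone may lose its acyl group in acid. The fallback sets out from 10 and comes back at 13, closing ring B before any phenol is freed. ICl in CH2Cl2 at −78 °C to rt triggers iodocyclisation of the o-methoxyaryl ynone. The ortho methoxy oxygen attacks the iodonium-activated alkyne 6-endo and chloride removes its methyl group, giving 3-iodo-5,7-dimethoxy-6,8-dimethyl-2-nonadecylchromen-4-one F4. Transfer hydrodeiodination (Pd(PPh3)4, HCO2Na, DMF, 80 °C) should give 5,7-dimethoxy-6,8-dimethyl-2-nonadecylchromen-4-one F5. This robust chromone is then demethylated with BBr3 in CH2Cl2 to 13.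

Step 2. Metalation may be incomplete or partly lateral (at the benzylic methyl), leaving mixtures that are hard to separate. The fallback sets out from 3 and comes back at 5, using electrophilic substitution in place of metalation. Vilsmeier–Haack formylation of 3 (POCl3, DMF) should give 2,4,6-trimethoxy-3-methylbenzaldehyde F6. Its electron-rich aldehyde is reduced to the methyl group by ionic hydrogenation (Et3SiH, TFA, CH2Cl2, rt), giving 5.

**Further compounds**
F1 | step 5 | 2,4,6-trimethoxy-3,5-dimethylbenzaldehyde | O=Cc1c(OC)c(C)c(OC)c(C)c1OC
F2 | step 5 | lithium henicos-1-yn-1-ide | CCCCCCCCCCCCCCCCCCCC#C[Li]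
F3 | step 5 | 1-(2,4,6-trimethoxy-3,5-dimethylphenyl)docos-2-yn-1-ol (racemic) | CCCCCCCCCCCCCCCCCCCC#CC(O)c1c(OC)c(C)c(OC)c(C)c1OC
F4 | step 7 | 3-iodo-5,7-dimethoxy-6,8-dimethyl-2-nonadecylchromen-4-one | CCCCCCCCCCCCCCCCCCCc1oc2c(C)c(OC)c(C)c(OC)c2c(=O)c1I
F5 | step 7 | 5,7-dimethoxy-6,8-dimethyl-2-nonadecylchromen-4-one | CCCCCCCCCCCCCCCCCCCc1cc(=O)c2c(OC)c(C)c(OC)c(C)c2o1
F6 | step 2 | 2,4,6-trimethoxy-3-methylbenzaldehyde | O=Cc1c(OC)cc(OC)c(C)c1OC
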